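**Retrosynthetic overview**
1. C40 → C15 + C10 + C15. The C11=C12 and C11'=C12' bonds come from E-selective Horner–Wadsworth–Emmons (HWE) olefinations of the C10 trienedial with two C15 phosphonates.
2. The two C15 phosphonates are the two enantiomers of one racemic 3-hydroxy-7,8-didehydro-β end group, separated by a lipase. The (3R) form becomes ring B unchanged and the (3S) form becomes ring A.
3. Ring A is tailored in the order of the natural pathway. First comes 5,6-epoxidation, steered by the sacrificial 3S-OH, which sets C6. Then C3 is dehydrogenated with β-opening of the oxirane, and C7≡C8 is hydrated to the 8-ketone.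
4. Key disconnection C1–C6: a cyclase-like, proton-initiated cation–olefin cyclisation of an acyclic C15 dienyne that already carries the C3 oxygen. That dienyne comes from an epichlorohydrin linchpin, isopropenyl and acetylide nucleophiles, a carboalumination and a Sonogashira coupling.
5. Ring order: carbocycles A and B are formed together in one flask (step 6). The transient oxirane on ring A follows (made in step 9, opened in step 10).

Assumption: carotenoid numbering is used in the comments (ring C1–C6, chain C7–C15, primes for the acetylenic half; ring A = keto end, ring B = acetylenic end), and 1 and 15 are bought as bulk intermediates of industrial carotenoid manufacture.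

**Step 1**
Reactants: 1 (2E)-3-methylpent-2-en-4-yn-1-ol; 2 triethyl phosphite
Product: 3 diethyl [(2E)-3-methylpent-2-en-4-yn-1-yl]phosphonate
Conditions: ZnI2 (1.2 equiv), 2 (2.5 equiv), THF, reflux, 16 h
Reagents that add atoms: none
Why: ZnI2-mediated direct Michaelis–Arbuzov-type phosphonylation of a primary allylic alcohol (transesterification, then zinc-assisted O→P allyl transfer at the unhindered terminus) keeps the E-alkene and leaves the terminal alkyne alone.

**Step 2**
Reactants: 4 rac-epichlorohydrin; 5 isopropenylmagnesium bromide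
Product: 6 rac-1-chloro-4-methylpent-4-en-2-ol
Conditions: 5 (1.1 equiv), CuI (10 mol %), THF, −40 → 0 °C; H2O/NH4Cl
Reagents that add atoms: none
Why: Copper-catalysed Grignard opening of the epoxide at its CH2 terminus (SN2) joins C1/C2 to the future C3 carbinol, which is deliberately left racemic.

**Step 3**
Reactants: 6 rac-1-chloro-4-methylpent-4-en-2-ol; 7 lithium acetylide–ethylenediamine complex
Product: 9 rac-6-methylhept-6-en-1-yn-4-ol, via methallyloxirane 8 (not isolated)
Conditions: 7 (3 equiv), DMSO, 0 °C → rt; H2O
Reagents that add atoms: none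
Why: The first equivalent of acetylide acts as base and closes the chlorohydrin to the epoxide (intramolecular Williamson reaction), and the second opens it at the CH2 terminus (SN2 epoxide alkynylation).

**Step 4**
Reactants: 9 rac-6-methylhept-6-en-1-yn-4-ol
Product: 10 rac-(1E)-1-iodo-2,6-dimethylhepta-1,6-dien-4-ol
Conditions: AlMe3 (3 equiv), Cp2ZrCl2 (25 mol %), CH2Cl2, 0 °C → rt, 18 h; I2 (1.3 equiv), THF, −30 °C; aq K2CO3
Reagents that add atoms: trimethylaluminium, C[Al](C)C; iodine, II
Why: Negishi zirconium-catalysed syn-carboalumination of the homopropargylic aluminium alkoxide puts the future C5 methyl on the internal carbon, iodinolysis with retention gives the E-iodide, and the 1,1-disubstituted alkene is inert to this catalyst.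

**Step 5**
Reactants: 10 rac-(1E)-1-iodo-2,6-dimethylhepta-1,6-dien-4-ol; 3 diethyl [(2E)-3-methylpent-2-en-4-yn-1-yl]phosphonate
Product: 11 rac-diethyl [(2E,6E)-9-hydroxy-3,7,11-trimethyldodeca-2,6,11-trien-4-yn-1-yl]phosphonate
Conditions: Pd(PPh3)4 (3 mol %), CuI (6 mol %), i-Pr2NH (3 equiv), THF, rt
Reagents that add atoms: none
Why: Sonogashira coupling (zerovalent palladium plus copper acetylide) of an alkenyl iodide proceeds with retention and tolerates the free alcohol and the phosphonate; the C5=C6 geometry is lost later anyway because C6 ends as a ring sp2 carbon.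

**Step 6 (key step; rings A and B)**
Reactants: 11 rac-diethyl [(2E,6E)-9-hydroxy-3,7,11-trimethyldodeca-2,6,11-trien-4-yn-1-yl]phosphonate
Product: 12 rac-diethyl {(2E)-5-[4-hydroxy-2,6,6-trimethylcyclohex-1-en-1-yl]-3-methylpent-2-en-4-yn-1-yl}phosphonate
Conditions: SnCl4 (2.2 equiv), CH2Cl2 (0.02 M), −78 → −30 °C, 3 h; aq NaHCO3
Reagents that add atoms: none
Why: Proposed new method: one SnCl4 binds the phosphonate oxygen and so lowers the basicity of the remote C7≡C8/C9=C10 end, while the second binds the C3 hydroxyl, whose proton becomes a Lewis-acid-assisted Brønsted acid delivered through a six-membered transition state to the neighbouring isopropenyl CH2, giving the same tertiary C1 cation that a lycopene cyclase makes; C5=C6 then attacks through C6 (6-endo, Markovnikov, chair) and loss of the propargylic H-6 gives the conjugated β-type ring, favoured because the slim alkynyl group removes the strain that favours the 4-ene isomer in the ionones; the C3 carbinol survives because its only trap for either cation is a reversible oxetane closure; the closest known reaction types are the acid cyclisation of pseudoionone to β-ionone and tin tetrachloride–alcohol proton-initiated polyene cyclisations.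

**Step 7**
Reactants: 12 rac-diethyl {(2E)-5-[4-hydroxy-2,6,6-trimethylcyclohex-1-en-1-yl]-3-methylpent-2-en-4-yn-1-yl}phosphonate
Product: 13 diethyl {(2E)-5-[(4R)-4-acetoxy-2,6,6-trimethylcyclohex-1-en-1-yl]-3-methylpent-2-en-4-yn-1-yl}phosphonate; 14 diethyl {(2E)-5-[(4S)-4-hydroxy-2,6,6-trimethylcyclohex-1-en-1-yl]-3-methylpent-2-en-4-yn-1-yl}phosphonate
Conditions: immobilised Burkholderia cepacia lipase, vinyl acetate (3 equiv), MTBE, 30 °C, to 50 % conversion; chromatography
Reagents that add atoms: vinyl acetate, C=COC(C)=O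
Why: Lipase kinetic resolution by irreversible transesterification (Kazlauskas rule with the CMe2 side as the large group, as in 3-hydroxy-β-ionone-type rings) acetylates only the (R)-alcohol, which fixes C3' of ring B and leaves the (S)-alcohol that will steer C6 of ring A, so both halves are used.

**Step 8**
Reactants: 13 (4R)-acetate phosphonate; 15 (2E,4E,6E)-2,7-dimethylocta-2,4,6-trienedial
Product: 17 (all-E,3R)-3-hydroxy-7,8-didehydro-12'-apo-β-caroten-12'-al, via (R)-hydroxy phosphonate 16 (not isolated)
Conditions: 13, NaOMe (3 equiv), DMF/MeOH 20:1, 0 °C, 20 min; then added to 15 (3 equiv), DMF, 0 °C → rt, dark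
Reagents that add atoms: none
Why: Methoxide first removes the acetate by transesterification and then drives an E-selective HWE olefination of the allylic phosphonate carbanion, the excess dialdehyde limits it to mono-olefination, and C3' is not involved.

**Step 9 (oxirane on ring A)**
Reactants: 14 (4S)-hydroxy phosphonate
Product: 18 diethyl {(2E)-5-[(1R,4R,6R)-4-hydroxy-2,2,6-trimethyl-7-oxabicyclo[4.1.0]heptan-1-yl]-3-methylpent-2-en-4-yn-1-yl}phosphonate (oxirane syn to the hydroxyl)
Conditions: VO(acac)2 (5 mol %), t-BuOOH (1.5 equiv, decane), CH2Cl2, 0 °C → rt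
Reagents that add atoms: tert-butyl hydroperoxide, CC(C)(C)OO
Why: Hydroxyl-directed vanadium-catalysed epoxidation of a homoallylic cyclohexenol delivers oxygen from the vanadate ester to the face carrying the 3S-OH, so only C5=C6 reacts and the C6–O bond is set in the spatial sense of 6S in the target (the descriptor reads R here only because alkynyl outranks C1).

**Step 10**
Reactants: 18 syn-epoxy alcohol phosphonate
Product: 20 diethyl {(2E)-5-[(1S)-1-hydroxy-2,6,6-trimethyl-4-oxocyclohex-2-en-1-yl]-3-methylpent-2-en-4-yn-1-yl}phosphonate, via epoxy ketone 19 (not isolated)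
Conditions: Dess–Martin periodinane (1.3 equiv), NaHCO3, CH2Cl2, 0 °C → rt; then Et3N (5 equiv), rt, 2 h
Reagents that add atoms: none
Why: Dess–Martin oxidation followed by E1cB opening of the β,γ-epoxy ketone removes H-4 and breaks only the C5–O bond, so the C6–O bond and its configuration are kept while the relay centre C3 is erased, as in the xanthoxin-to-abscisic-aldehyde conversion.

**Step 11**
Reactants: 20 (1S)-hydroxy enone alkynyl phosphonate
Product: 21 diethyl {(2E)-5-[(1S)-1-hydroxy-2,6,6-trimethyl-4-oxocyclohex-2-en-1-yl]-3-methyl-4-oxopent-2-en-1-yl}phosphonate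
Conditions: (Ph3P)AuNTf2 (5 mol %), H2O (10 equiv), 1,4-dioxane, 40 °C
Reagents that add atoms: water, O
Why: In this gold-catalysed alkyne hydration water attacks C8, the alkyne carbon conjugated to the C9=C10 donor and remote from the electron-withdrawing carbinol, while Meyer–Schuster loss of the C6–OH is held back because a C6 cation would be vinylogously α to the ring ketone; C6 is untouched.

**Step 12**
Reactants: 21 keto phosphonate; 17 C25 apocarotenal
Product: 22 target, (3'R,6S)-3',6-dihydroxy-7',8'-didehydro-7,8-dihydro-ε,β-carotene-3,8-dione (all-E)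
Conditions: LiCl (4 equiv), DBU (1.5 equiv), MeCN/THF, 0 °C → rt, argon, dark
Reagents that add atoms: none
Why: In this Masamune–Roush HWE olefination the vinylogous β-keto phosphonate is acidic enough for LiCl/DBU, a base too weak to form the tertiary alkoxide that would start retro-aldol cleavage; the stabilised carbanion gives E-C11=C12, the α-methyl enone keeps E-C9=C10, and no stereocentre is touched.

**Compound list**
1 | (2E)-3-methylpent-2-en-4-yn-1-ol | C#C/C(C)=C/CO | starting material
2 | triethyl phosphite | CCOP(OCC)OCC | starting material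
3 | diethyl [(2E)-3-methylpent-2-en-4-yn-1-yl]phosphonate | C#C/C(C)=C/CP(=O)(OCC)OCC | intermediate
4 | rac-epichlorohydrin | ClCC1CO1 | starting material
5 | isopropenylmagnesium bromide | CC(=C)[Mg]Br | starting material
6 | rac-1-chloro-4-methylpent-4-en-2-ol | CC(=C)CC(O)CCl | intermediate
7 | lithium acetylide–ethylenediamine complex | [Li]C#C.NCCN | starting material
8 | rac-2-(2-methylprop-2-en-1-yl)oxirane (not isolated) | CC(=C)CC1CO1 | intermediate
9 | rac-6-methylhept-6-en-1-yn-4-ol | CC(=C)CC(O)CC#C | intermediate
10 | rac-(1E)-1-iodo-2,6-dimethylhepta-1,6-dien-4-ol | CC(=C)CC(O)C/C(C)=C/I | intermediate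
11 | rac-diethyl [(2E,6E)-9-hydroxy-3,7,11-trimethyldodeca-2,6,11-trien-4-yn-1-yl]phosphonate | CC(=C)CC(O)C/C(C)=C/C#C/C(C)=C/CP(=O)(OCC)OCC | intermediate
12 | rac-diethyl {(2E)-5-[4-hydroxy-2,6,6-trimethylcyclohex-1-en-1-yl]-3-methylpent-2-en-4-yn-1-yl}phosphonate | CCOP(=O)(OCC)C/C=C(\C)C#CC1=C(C)CC(O)CC1(C)C | intermediate
13 | (4R)-acetate of 12 | CCOP(=O)(OCC)C/C=C(\C)C#CC1=C(C)C[C@@H](OC(C)=O)CC1(C)C | intermediate
14 | (4S)-enantiomer of 12 | CCOP(=O)(OCC)C/C=C(\C)C#CC1=C(C)C[C@H](O)CC1(C)C | intermediate
15 | (2E,4E,6E)-2,7-dimethylocta-2,4,6-trienedial | O=C/C(C)=C/C=C/C=C(\C)C=O | starting material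
16 | (4R)-enantiomer of 12 (not isolated) | CCOP(=O)(OCC)C/C=C(\C)C#CC1=C(C)C[C@@H](O)CC1(C)C | intermediate
17 | (all-E,3R)-3-hydroxy-7,8-didehydro-12'-apo-β-caroten-12'-al | O=C/C(C)=C/C=C/C=C(C)/C=C/C=C(\C)C#CC1=C(C)C[C@@H](O)CC1(C)C | intermediate
18 | syn-epoxy alcohol, (1R,4R,6R)-7-oxabicyclo[4.1.0]heptane phosphonate | CCOP(=O)(OCC)C/C=C(\C)C#C[C@@]12O[C@]1(C)C[C@H](O)CC2(C)C | intermediate
19 | (1R,6R)-epoxy ketone phosphonate (not isolated) | CCOP(=O)(OCC)C/C=C(\C)C#C[C@@]12O[C@]1(C)CC(=O)CC2(C)C | intermediate
20 | (1S)-1-hydroxy-4-oxocyclohex-2-enyl alkynyl phosphonate | CCOP(=O)(OCC)C/C=C(\C)C#C[C@@]1(O)C(C)=CC(=O)CC1(C)C | intermediate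
21 | (1S)-1-hydroxy-4-oxocyclohex-2-enyl 4-oxopentenyl phosphonate | CCOP(=O)(OCC)C/C=C(\C)C(=O)C[C@@]1(O)C(C)=CC(=O)CC1(C)C | intermediate
22 | target (6S,3'R, all-E) | CC1=CC(=O)CC(C)(C)[C@@]1(O)CC(=O)/C(C)=C/C=C/C(C)=C/C=C/C=C(C)/C=C/C=C(\C)C#CC1=C(C)C[C@@H](O)CC1(C)C | target

**Totals**
Total steps: 12. Longest linear sequence: 10 (steps 2, 3, 4, 5, 6, 7, 9, 10, 11, 12).

**Three steps most likely to fail**

Step 6 (cyclisation). The risks are protonation of the dienyne at C8, retro-Prins loss of isobutene from the C1 cation, and incomplete convergence of the 4-ene isomer onto the conjugated ring. The fallback sets out from 10 and comes back at 12.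
- Compound 10 is coupled first with ethynyltrimethylsilane (Pd(PPh3)4, CuI, i-Pr2NH). This gives rac-(6E)-2,6-dimethyl-9-(trimethylsilyl)nona-1,6-dien-8-yn-4-ol F1.
- The ring closure is then run on this short, silyl-capped enyne, which has no second alkene and no phosphonate. Ordinary Brønsted acid (MeSO3H, CH2Cl2, −20 °C) gives rac-3,5,5-trimethyl-4-[(trimethylsilyl)ethynyl]cyclohex-3-en-1-ol F2.
- K2CO3/MeOH then gives rac-4-ethynyl-3,5,5-trimethylcyclohex-3-en-1-ol F3.
- The C9–C11 unit is attached afterwards with reversed polarity. But-2-yn-1-ol is hydrozirconated and iodinated (Cp2ZrHCl; I2) to (2E)-3-iodobut-2-en-1-ol F4.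
- F4 is phosphonylated as in step 1 to diethyl [(2E)-3-iodobut-2-en-1-yl]phosphonate F5.
- Sonogashira coupling of F3 with F5 gives 12.

Step 11 (hydration). The risks are Meyer–Schuster dehydration to the exocyclic dienedione and attack of water at C7. The fallback sets out from 20 and comes back at 21.
- Direct hydration is replaced by a hydrosilylation–oxidation aldol surrogate.
- [Cp*Ru(MeCN)3]PF6 (2 mol %) and (EtO)3SiH in CH2Cl2 at 0 °C add H and Si trans across the alkyne, with silicon on C8, the carbon distal to the carbinol. This gives the C8-triethoxysilyl alkene F6.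
- Tamao–Fleming oxidation (KF, KHCO3, H2O2, THF/MeOH) converts the C–Si bond into the 8-ketone 21.

Step 12 (final olefination). The risks are a sluggish reaction of the α-methyl polyenal under the weak base, retro-aldol cleavage, and oxa-Michael closure of 21. The fallback sets out from 20 (with 17) and comes back at 22.
- The order of olefination and hydration is reversed.
- Compound 20 is deprotonated with LiHMDS (2.2 equiv, THF, −78 °C). A propargylic alkoxide has no retro-aldol path, so the strong base is safe here.
- Condensation with 17 gives the 7,8-didehydro C40 precursor (C7≡C8 in place of CH2–C=O) F7.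
- The last step is then a hydratase-like hydration with (Ph3P)AuNTf2/H2O in dioxane. It should take the alkyne polarised by the free carbinol rather than the ring-shielded, doubly conjugated C7'≡C8'.

**Further compounds**
F1 | step 6 | rac-(6E)-2,6-dimethyl-9-(trimethylsilyl)nona-1,6-dien-8-yn-4-ol | CC(=C)CC(O)C/C(C)=C/C#C[Si](C)(C)C
F2 | step 6 | rac-3,5,5-trimethyl-4-[(trimethylsilyl)ethynyl]cyclohex-3-en-1-ol | C[Si](C)(C)C#CC1=C(C)CC(O)CC1(C)C
F3 | step 6 | rac-4-ethynyl-3,5,5-trimethylcyclohex-3-en-1-ol | C#CC1=C(C)CC(O)CC1(C)C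
F4 | step 6 | (2E)-3-iodobut-2-en-1-ol | C/C(I)=C\CO
F5 | step 6 | diethyl [(2E)-3-iodobut-2-en-1-yl]phosphonate | C/C(I)=C\CP(=O)(OCC)OCC
F6 | step 11 | C8-triethoxysilyl alkene from trans-hydrosilylation of 20 | CCOP(=O)(OCC)C/C=C(\C)/C([Si](OCC)(OCC)OCC)=C/[C@@]1(O)C(C)=CC(=O)CC1(C)C
F7 | step 12 | 7,8-didehydro C40 precursor (6S,3'R, all-E) | CC1=CC(=O)CC(C)(C)[C@@]1(O)C#C/C(C)=C/C=C/C(C)=C/C=C/C=C(C)/C=C/C=C(\C)C#CC1=C(C)C[C@@H](O)CC1(C)C
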